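All runs are simulated with constants of no real substance; scatter was added.

At the time of reading, 50 min, the spring flask stands 10.0 min past its last reading, so your task is to carry the fall of starting material across that gap.

| flask | starting material | free enzyme | temperature | remark | time |
|---|---|---|---|---|---|
| spring | 0.010 M | 0.01 mol% | 37 °C | the very flask that is asked about, followed so far |  |
| dawn | 0.010 M | 0.015 mol% | 32 °C | run made earlier |  |
| flask | 0.010 M | 0.01 mol% | 37 °C |  | 50 min |

| run | time / min | target / % | starting material / % |
|---|---|---|---|
| spring | 3.00 | 26.9 | 72.5 |
| spring | 8.00 | 46.8 | 53.2 |
| spring | 15.0 | 61.6 | 39.6 |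
| spring | 40.0 | 76.3 | 23.5 |
| dawn | 0.417 | 7.7 | 92.5 |
| dawn | 1.00 | 16.1 | 83.5 |
| dawn | 2.00 | 27.4 | 72.2 |
| dawn | 5.00 | 47.4 | 52.0 |

(each reading ± 0.5 percentage points)

- west: change nothing and wait 15 min more
- north-east: at 50 min raise the temperature by 20 K, then wait 15 min
- east: at 50 min take out 90 % of the target then present, then wait 15 min
- south: at 50 min add free enzyme, 50.0 % of the amount charged, then wait 15 min

- target, in percent of the starting material first charged, at 50 min
- the remedy with the largest gain of target, or "none" below 2 percentage points (west / north-east / east / south / none)
- target present, with what was taken out counted in, in percent of the starting material first charged, after north-east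
- target present, with what was taken out counted in, in percent of the starting material first charged, after east

- removed target is counted in
- additions bring no volume worth counting

Start with the rate constant. At first order, k = ln(ratio of [starting material])/(interval) stays put. In spring it is 0.0619 min⁻¹ between the first two readings but 0.0209 min⁻¹ between the last two, so do not freeze k. The balance at 40.0 min reads 99.8 %, which is full within the scatter, so reckon the target as what is missing from the starting material.

Now look for what does hold still. Compare equal factors of time instead of equal intervals, and define the tail exponent: the fall of ln[starting material] per unit of ln(time). Between the last two spring readings it is 0.532, and between the two before them 0.470, so, as far as these scattered readings show, it is nearly constant in the spring tail. Freeze it. My own reckoning multiplies the last reading by (ratio of times) raised to that exponent, which leaves the target at 79.1 % at 50 min. By the same reckoning, waiting 15 min more, as in west, adds 2.7 percentage points.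

The forecast gives 78.5 % for now, which is 0.60 points below my figure. It names south as best, with 79.5 % after north-east and 83.2 % after east, while granting that “the choice of remedy is uncertain”.

The flask gives 79.2 % at 50 min. The best remedy is south, with a gain of 9.4 points, against 2.3 points for west; north-east ends at 79.8 % and east, with what was taken out counted in, at 81.5 %.

    free enzyme → unfolded enzyme (k = 3.59 × 10⁻⁵ s⁻¹, Ea = 220 kJ mol⁻¹)
    starting material + free enzyme → target + free enzyme, rate k2*[starting material]^2.5*[free enzyme]/(1 + ([starting material]/Kh2)^2.5) (2.80 mM, k = 6.13 × 10⁷ M⁻²·⁵ s⁻¹, Ea = 9.00 kJ mol⁻¹)
    2 free enzyme → spent catalyst (k = 3740 M⁻¹ s⁻¹, Ea = 36.0 kJ mol⁻¹)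
    (constants at 37 °C)

At the charged loading of this flask, free enzyme has a first half-life by pairing alone, a second-order deactivation, of 2.23 min, against 5.4 h by unfolding alone. At 50.0 min the catalyst charged to this flask stands as 94.5 % spent catalyst, 1.49 % unfolded enzyme and 4.03 % free enzyme. The answer to now moves by 5 points at a loading of 0.0067 mol% or 0.018 mol%, so a run showing a shift of that size would part from the forecast. From 25.0 min to 50.0 min this flask's tail exponent is 0.521. Frozen at 0.532 on the dawn flask from 5.00 min, it gives 84.7 % target at 50 min, where that flask stands at 85.6 %.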